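Cuts, in retrosynthetic order:
- twelve O-benzyl groups and two C8–Br caps
- the interflavan bond C4(upper)–C6(lower)
- the 3'-O- and 3-O-galloyl esters of the lower unit, back to (−)-epigallocatechin
- in the upper C ring the bond O1–C2, with O1 put back on C3

Ring change: the last cut shrinks the upper pyran ring (O1, C2, C3, C4, C4a, C8a) to the furan ring (O1, C3, C4, C4a, C8a) of a flat, achiral 2-benzylbenzofuran, in which C2 is the exocyclic CH2.
Enabling feature: O1 and O-3 stand on neighbouring carbons beside the 5,7-dioxygenated A ring, so the furan epoxide opens to an o-quinone methide with a C3 ketone. C2 is benzylic to ring B and α to that ketone, so it enolises and O1 closes on C2.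
Forward order: ring A (bought) → furan ring (Rap–Stoermer) → CH2 at C2 → oxidative ring expansion to the racemic flavan-3-one → cis-alcohol → C4 ether and C8 cap. The lower unit is protected, esterified twice and capped at C8. A cationic C4→C6 union and one hydrogenolysis finish the route.
Stereochemistry: upper C2 and C3 come from one asymmetric hydrogenation with dynamic kinetic resolution, upper C4 from attack anti to the axial 3-OH, and lower C2 and C3 from the chiral pool.

Key step: step 4

Remark: flavan numbering (O1, C2, C3, C4, C4a, C5–C8, C8a, B ring primed) is used for all atoms, also at the benzofuran stage. The hand of the hydrogenation catalyst in step 5 is assigned by analogy with 2-aryl- and 2-alkoxycyclohexanones, and its mirror image is taken if a test run shows the opposite sense.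

Step 1
Reactants: 1 2,4,6-trihydroxybenzaldehyde
Product: 2 2,4-bis(benzyloxy)-6-hydroxybenzaldehyde
Conditions: BnBr (2.05 equiv), K2CO3 (2.1 equiv), DMF, 0 °C to rt
Reagents that add atoms: benzyl bromide BrCc1ccccc1
Why: Williamson etherification in which one ortho OH stays free because it is held in a hydrogen bond to the formyl oxygen and only two equivalents of halide are offered.

Step 2
Reactants: 2 2,4-bis(benzyloxy)-6-hydroxybenzaldehyde; 3 2-bromo-1-[4-(benzyloxy)phenyl]ethan-1-one
Product: 5 [4,6-bis(benzyloxy)-1-benzofuran-2-yl][4-(benzyloxy)phenyl]methanone, via phenacyl ether 4 (not isolated)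
Conditions: K2CO3 (2.5 equiv), DMF, 80 °C
Reagents that add atoms: none
Why: Rap–Stoermer benzofuran synthesis, in which O-alkylation, intramolecular aldol addition of the activated OCH2 to the aldehyde and dehydration assemble all fifteen skeletal carbons of the upper unit as a 2-aroylbenzofuran.

Step 3
Reactants: 5 [4,6-bis(benzyloxy)-1-benzofuran-2-yl][4-(benzyloxy)phenyl]methanone
Product: 7 4,6-bis(benzyloxy)-2-[4-(benzyloxy)benzyl]-1-benzofuran, via hydrazone 6 (not isolated)
Conditions: N2H4·H2O, KOH, diethylene glycol, 130 to 195 °C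
Reagents that add atoms: none
Why: Wolff–Kishner reduction (Huang-Minlon variant) of the diaryl-type ketone to CH2, which the benzyl ethers and the benzofuran tolerate because the medium is only basic.

Step 4
Reactants: 7 4,6-bis(benzyloxy)-2-[4-(benzyloxy)benzyl]-1-benzofuran
Product: 12 rac-5,7-bis(benzyloxy)-2-[4-(benzyloxy)phenyl]chroman-3-one, via benzofuran epoxide 8 (not isolated), via keto o-quinone methide 9 (not isolated), via dienol o-quinone methide 10 (not isolated), via 2H-chromen-3-ol 11 (not isolated)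
Conditions: DMDO (1.0 equiv, acetone), CH2Cl2, 0.01 M, −78 to −30 °C; then Et3N (0.2 equiv), −30 °C to rt
Reagents that add atoms: dimethyldioxirane CC1(C)OO1
Why: Proposed new method: DMDO transfers one oxygen to the most electron-rich π bond of 7, the furan C3=C4 enol ether (concerted spiro transition state, closes the oxirane of 8), and the 5,7-benzyloxy groups push 8 open by cleavage of C4–O(epoxide) and C3–O1 to the Z-configured keto o-quinone methide 9, the known valence isomerism of benzofuran epoxides. Et3N enolises the C2 methylene, which is benzylic to ring B and α to the C3 ketone, to dienol 10, whose O1=C8a–C4a=C4–C3=C2 oxatriene closes the six-membered ring by a thermal disrotatory oxa-6π electrocyclisation (new bond O1–C2) with rearomatisation of ring A, and enol 11 ketonises to 12. In sum O1 walks from C3 to C2, the exocyclic C2 enters the ring and the five-membered ring becomes six-membered; the closest known reaction types are the Achmatowicz oxidative ring expansion of furfuryl systems and the vinyl o-quinone methide to 2H-chromene electrocyclisation. The only new stereocentre, C2, is formed without control and on purpose, because it is α to the ketone, stereolabile, and is fixed in step 5. Chemoselectivity (furan double bond before arenes, benzyl ethers and the diarylmethane CH2) rests on its enol-ether character at −78 °C and on one equivalent of oxidant, and the Z geometry needed for closure is inherited from the cis-fused epoxide. The competing 1,2-hydride shift to a coumaranone needs positive charge on C3, whereas the A-ring donors place it on C4, and high dilution holds back quinone methide dimerisation.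

Step 5
Reactants: 12 rac-5,7-bis(benzyloxy)-2-[4-(benzyloxy)phenyl]chroman-3-one
Product: 13 (2R,3R)-5,7-bis(benzyloxy)-2-[4-(benzyloxy)phenyl]chroman-3-ol (5,7,4'-tri-O-benzylepiafzelechin)
Conditions: H2 (50 atm), RuCl2[(R)-Xyl-SDP][(S,S)-DPEN] (0.5 mol %), t-BuOK (10 mol %), i-PrOH/toluene, rt
Reagents that add atoms: none
Why: Noyori asymmetric hydrogenation with dynamic kinetic resolution, as known for 2-aryl- and 2-alkoxycycloalkanones: C2 racemises through the enolate faster than the ketone is reduced, and the catalyst takes the (2R)-ketone from the face away from the 2-aryl group, which sets C3 as R and locks C2 as R in the 2,3-cis alcohol.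

Step 6
Reactants: 13 (2R,3R)-5,7-bis(benzyloxy)-2-[4-(benzyloxy)phenyl]chroman-3-ol
Product: 14 4β-(2-ethoxyethoxy)-5,7,4'-tri-O-benzylepiafzelechin (2,3-cis-3,4-trans)
Conditions: DDQ (2 equiv), 2-ethoxyethanol (5 equiv), CH2Cl2, rt
Reagents that add atoms: 2-ethoxyethanol CCOCCO
Why: DDQ benzylic oxidation, in which hydride abstraction at C4 gives the cation stabilised by the 5,7-dioxygenated A ring and the alcohol adds anti to the axial 3-OH, so the new C4 centre is 3,4-trans as known for benzylated epicatechin.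

Step 7
Reactants: 14 4β-(2-ethoxyethoxy)-5,7,4'-tri-O-benzylepiafzelechin
Product: 15 8-bromo-4β-(2-ethoxyethoxy)-5,7,4'-tri-O-benzylepiafzelechin
Conditions: NBS (1.0 equiv), CH2Cl2, −78 to −20 °C
Reagents that add atoms: N-bromosuccinimide O=C1CCC(=O)N1Br
Why: Electrophilic aromatic bromination at C8, the most reactive and less crowded A-ring position of benzylated flavan-3-ols, which caps the site through which the electrophile would otherwise condense with itself.

Step 8
Reactants: 16 (−)-epigallocatechin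
Product: 17 3',4'-O-(diphenylmethylene)epigallocatechin
Conditions: Ph2CCl2 (1.1 equiv), K2CO3, MeCN, rt, Ar
Reagents that add atoms: dichlorodiphenylmethane ClC(Cl)(c1ccccc1)c1ccccc1
Why: Ketalisation of vicinal phenols, possible only on the pyrogallol B ring, whose two equivalent pairs of neighbouring OH groups give one 1,3-benzodioxole and leave one B-ring OH distinct.

Step 9
Reactants: 17 3',4'-O-(diphenylmethylene)epigallocatechin
Product: 18 5,7,5'-tri-O-benzyl-3',4'-O-(diphenylmethylene)epigallocatechin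
Conditions: BnBr (3.3 equiv), K2CO3, DMF, 0 °C to rt
Reagents that add atoms: benzyl bromide BrCc1ccccc1
Why: Williamson etherification of the three free phenols, with the aliphatic 3-OH untouched by carbonate base and C2 safe from epimerisation because no free 4'-phenol is present.

Step 10
Reactants: 18 5,7,5'-tri-O-benzyl-3',4'-O-(diphenylmethylene)epigallocatechin; 19 3,4,5-tris(benzyloxy)benzoic acid
Product: 20 5,7,5'-tri-O-benzyl-3',4'-O-(diphenylmethylene)epigallocatechin 3-O-[3,4,5-tris(benzyloxy)benzoate]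
Conditions: DCC (1.5 equiv), DMAP, CH2Cl2, rt
Reagents that add atoms: none
Why: Steglich esterification of the only free hydroxyl, with retention at C3 because the C3–O bond is not broken.

Step 11
Reactants: 20 5,7,5'-tri-O-benzyl-3',4'-O-(diphenylmethylene)epigallocatechin 3-O-[3,4,5-tris(benzyloxy)benzoate]
Product: 21 5,7,5'-tri-O-benzylepigallocatechin 3-O-[3,4,5-tris(benzyloxy)benzoate]
Conditions: AcOH/H2O 4:1, 80 °C
Reagents that add atoms: none
Why: Acid hydrolysis of the diphenylmethylene ketal frees the 3',4'-catechol, while benzyl ethers and the alkyl gallate are stable to aqueous acetic acid.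

Step 12
Reactants: 21 5,7,5'-tri-O-benzylepigallocatechin 3-O-[3,4,5-tris(benzyloxy)benzoate]; 19 3,4,5-tris(benzyloxy)benzoic acid
Product: 22 5,7,5'-tri-O-benzylepigallocatechin 3,3'-bis-O-[3,4,5-tris(benzyloxy)benzoate] (4'-OH free)
Conditions: 19 (1.05 equiv), DCC, DMAP (cat.), CH2Cl2, −20 to 0 °C
Reagents that add atoms: none
Why: Steglich esterification under steric control: 3'-OH has a free ortho position whereas 4'-OH is flanked by 5'-OBn and the 3'-oxygen, so the bulky acyl donor should take O-3', DMAP-mediated acyl migration should drain any 4'-ester to the same less crowded ester, and the hindered 4'-OH is carried free.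

Step 13
Reactants: 22 5,7,5'-tri-O-benzylepigallocatechin 3,3'-bis-O-[3,4,5-tris(benzyloxy)benzoate]
Product: 23 8-bromo-5,7,5'-tri-O-benzylepigallocatechin 3,3'-bis-O-[3,4,5-tris(benzyloxy)benzoate]
Conditions: NBS (1.0 equiv), CH2Cl2, −78 °C
Reagents that add atoms: N-bromosuccinimide O=C1CCC(=O)N1Br
Why: Electrophilic aromatic bromination as a halogen cap: C8 is the most reactive A-ring site, and the free 4'-OH activates only substituted B-ring positions, so C6 is left as the sole nucleophilic carbon.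

Step 14
Reactants: 15 8-bromo-4β-(2-ethoxyethoxy)-5,7,4'-tri-O-benzylepiafzelechin; 23 8-bromo-5,7,5'-tri-O-benzylepigallocatechin 3,3'-bis-O-[3,4,5-tris(benzyloxy)benzoate]
Product: 24 protected 8,8-dibromo epiafzelechin-(4β→6)-epigallocatechin 3,3'-digallate
Conditions: 23 (2 equiv), TMSOTf (0.3 equiv), 4 Å MS, CH2Cl2, −78 to −30 °C
Reagents that add atoms: none
Why: Lewis-acid-promoted Friedel–Crafts coupling of a flavan-4-yl cation: the A-ring-stabilised C4 cation is attacked on its β face, anti to the axial 3-OH of the 2,3-cis unit (new C4 centre, 3,4-trans), by C6 of 23 because both C8 positions carry bromine, and the excess of 23 outcompetes the bromine-deactivated C6 of 15.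

Step 15
Reactants: 24 protected 8,8-dibromo epiafzelechin-(4β→6)-epigallocatechin 3,3'-digallate
Product: 25 epiafzelechin-(4β→6)-epigallocatechin 3,3'-di-O-gallate (target)
Conditions: H2 (1 atm), 20 % Pd(OH)2/C, NaOAc (2.2 equiv), THF/MeOH/H2O, rt
Reagents that add atoms: none
Why: Catalytic hydrogenolysis removes twelve benzyl ethers and both aryl bromides in one operation while acetate buffers the HBr, and no stereocentre, ester or interflavan bond is touched under these neutral conditions.

Compound list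
1 | 2,4,6-trihydroxybenzaldehyde | O=Cc1c(O)cc(O)cc1O | starting material
2 | 2,4-bis(benzyloxy)-6-hydroxybenzaldehyde | O=Cc1c(O)cc(OCc2ccccc2)cc1OCc1ccccc1 | intermediate
3 | 2-bromo-1-[4-(benzyloxy)phenyl]ethan-1-one | O=C(CBr)c1ccc(OCc2ccccc2)cc1 | starting material
4 | 2,4-bis(benzyloxy)-6-{2-[4-(benzyloxy)phenyl]-2-oxoethoxy}benzaldehyde (phenacyl ether, not isolated) | O=Cc1c(OCC(=O)c2ccc(OCc3ccccc3)cc2)cc(OCc2ccccc2)cc1OCc1ccccc1 | intermediate
5 | [4,6-bis(benzyloxy)-1-benzofuran-2-yl][4-(benzyloxy)phenyl]methanone | O=C(c1cc2c(OCc3ccccc3)cc(OCc3ccccc3)cc2o1)c1ccc(OCc2ccccc2)cc1 | intermediate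
6 | hydrazone of 5 (not isolated) | NN=C(c1cc2c(OCc3ccccc3)cc(OCc3ccccc3)cc2o1)c1ccc(OCc2ccccc2)cc1 | intermediate
7 | 4,6-bis(benzyloxy)-2-[4-(benzyloxy)benzyl]-1-benzofuran | C(c1cc2c(OCc3ccccc3)cc(OCc3ccccc3)cc2o1)c1ccc(OCc2ccccc2)cc1 | intermediate
8 | 2,3-epoxide of 7 (racemic, cis-fused oxirenobenzofuran, not isolated) | C(C12OC1c1c(OCc3ccccc3)cc(OCc3ccccc3)cc1O2)c1ccc(OCc2ccccc2)cc1 | intermediate
9 | (Z)-3,5-bis(benzyloxy)-6-{3-[4-(benzyloxy)phenyl]-2-oxopropylidene}cyclohexa-2,4-dien-1-one (keto o-quinone methide, not isolated) | O=C(Cc1ccc(OCc2ccccc2)cc1)/C=C1\C(=O)C=C(OCc2ccccc2)C=C1OCc1ccccc1 | intermediate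
10 | C2=C3 enol of 9 (dienol o-quinone methide, not isolated) | OC(=Cc1ccc(OCc2ccccc2)cc1)/C=C1\C(=O)C=C(OCc2ccccc2)C=C1OCc1ccccc1 | intermediate
11 | rac-5,7-bis(benzyloxy)-2-[4-(benzyloxy)phenyl]-2H-chromen-3-ol (not isolated) | OC1=Cc2c(OCc3ccccc3)cc(OCc3ccccc3)cc2OC1c1ccc(OCc2ccccc2)cc1 | intermediate
12 | rac-5,7-bis(benzyloxy)-2-[4-(benzyloxy)phenyl]chroman-3-one | O=C1Cc2c(OCc3ccccc3)cc(OCc3ccccc3)cc2OC1c1ccc(OCc2ccccc2)cc1 | intermediate
13 | (2R,3R)-5,7-bis(benzyloxy)-2-[4-(benzyloxy)phenyl]chroman-3-ol (5,7,4'-tri-O-benzylepiafzelechin) | O[C@@H]1Cc2c(OCc3ccccc3)cc(OCc3ccccc3)cc2O[C@@H]1c1ccc(OCc2ccccc2)cc1 | intermediate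
14 | 4β-(2-ethoxyethoxy)-5,7,4'-tri-O-benzylepiafzelechin (2,3-cis, 3,4-trans) | CCOCCO[C@H]1c2c(OCc3ccccc3)cc(OCc3ccccc3)cc2O[C@H](c2ccc(OCc3ccccc3)cc2)[C@@H]1O | intermediate
15 | 8-bromo-4β-(2-ethoxyethoxy)-5,7,4'-tri-O-benzylepiafzelechin | CCOCCO[C@H]1c2c(OCc3ccccc3)cc(OCc3ccccc3)c(Br)c2O[C@H](c2ccc(OCc3ccccc3)cc2)[C@@H]1O | intermediate
16 | (−)-epigallocatechin, (2R,3R) | O[C@@H]1Cc2c(O)cc(O)cc2O[C@@H]1c1cc(O)c(O)c(O)c1 | starting material
17 | 3',4'-O-(diphenylmethylene)epigallocatechin | O[C@@H]1Cc2c(O)cc(O)cc2O[C@@H]1c1cc(O)c2OC(c3ccccc3)(c3ccccc3)Oc2c1 | intermediate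
18 | 5,7,5'-tri-O-benzyl-3',4'-O-(diphenylmethylene)epigallocatechin | O[C@@H]1Cc2c(OCc3ccccc3)cc(OCc3ccccc3)cc2O[C@@H]1c1cc(OCc2ccccc2)c2OC(c3ccccc3)(c3ccccc3)Oc2c1 | intermediate
19 | 3,4,5-tris(benzyloxy)benzoic acid | OC(=O)c1cc(OCc2ccccc2)c(OCc2ccccc2)c(OCc2ccccc2)c1 | starting material
20 | 5,7,5'-tri-O-benzyl-3',4'-O-(diphenylmethylene)epigallocatechin 3-O-[3,4,5-tris(benzyloxy)benzoate] | O=C(O[C@@H]1Cc2c(OCc3ccccc3)cc(OCc3ccccc3)cc2O[C@@H]1c1cc(OCc2ccccc2)c2OC(c3ccccc3)(c3ccccc3)Oc2c1)c1cc(OCc2ccccc2)c(OCc2ccccc2)c(OCc2ccccc2)c1 | intermediate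
21 | 5,7,5'-tri-O-benzylepigallocatechin 3-O-[3,4,5-tris(benzyloxy)benzoate] (3',4'-diol) | O=C(O[C@@H]1Cc2c(OCc3ccccc3)cc(OCc3ccccc3)cc2O[C@@H]1c1cc(O)c(O)c(OCc2ccccc2)c1)c1cc(OCc2ccccc2)c(OCc2ccccc2)c(OCc2ccccc2)c1 | intermediate
22 | 5,7,5'-tri-O-benzylepigallocatechin 3,3'-bis-O-[3,4,5-tris(benzyloxy)benzoate] (4'-OH free) | O=C(Oc1cc([C@H]2Oc3cc(OCc4ccccc4)cc(OCc4ccccc4)c3C[C@H]2OC(=O)c2cc(OCc3ccccc3)c(OCc3ccccc3)c(OCc3ccccc3)c2)cc(OCc2ccccc2)c1O)c1cc(OCc2ccccc2)c(OCc2ccccc2)c(OCc2ccccc2)c1 | intermediate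
23 | 8-bromo derivative of 22 | O=C(Oc1cc([C@H]2Oc3c(Br)c(OCc4ccccc4)cc(OCc4ccccc4)c3C[C@H]2OC(=O)c2cc(OCc3ccccc3)c(OCc3ccccc3)c(OCc3ccccc3)c2)cc(OCc2ccccc2)c1O)c1cc(OCc2ccccc2)c(OCc2ccccc2)c(OCc2ccccc2)c1 | intermediate
24 | protected dimer: 8-bromo-5,7,4'-tri-O-benzylepiafzelechin-(4β→6)-8-bromo-5,7,5'-tri-O-benzylepigallocatechin 3,3'-bis-O-[3,4,5-tris(benzyloxy)benzoate] | O=C(Oc1cc([C@H]2Oc3c(Br)c(OCc4ccccc4)c([C@H]4c5c(OCc6ccccc6)cc(OCc6ccccc6)c(Br)c5O[C@H](c5ccc(OCc6ccccc6)cc5)[C@@H]4O)c(OCc4ccccc4)c3C[C@H]2OC(=O)c2cc(OCc3ccccc3)c(OCc3ccccc3)c(OCc3ccccc3)c2)cc(OCc2ccccc2)c1O)c1cc(OCc2ccccc2)c(OCc2ccccc2)c(OCc2ccccc2)c1 | intermediate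
25 | epiafzelechin-(4β→6)-epigallocatechin 3,3'-di-O-gallate | O=C(Oc1cc([C@H]2Oc3cc(O)c([C@H]4c5c(O)cc(O)cc5O[C@H](c5ccc(O)cc5)[C@@H]4O)c(O)c3C[C@H]2OC(=O)c2cc(O)c(O)c(O)c2)cc(O)c1O)c1cc(O)c(O)c(O)c1 | target

Total step count: 15. Longest linear sequence: 9 steps (steps 1–7, 14, 15).

Steps most likely to fail

Step 4.
- What may go wrong: enolisation may be slower than dimerisation or nucleophilic trapping of the quinone methide. The base may isomerise the epoxide into the allylic-alcohol manifold. A 1,2-hydride shift of the epoxide may compete, and the enol may be over-oxidised.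
- Fallback (known chemistry): it sets out from 2 and comes back to the route at 12. Claisen–Schmidt condensation of 2 with 4'-(benzyloxy)acetophenone (KOH, EtOH) should give the 2-hydroxychalcone F1. Luche reduction (NaBH4, CeCl3, MeOH) should give the allylic alcohol F2. Warming with PPTS in toluene should dehydrate it, through the vinyl o-quinone methide and oxa-6π closure, to the flav-3-ene F3. Hydroboration–oxidation (BH3·THF, then H2O2, NaOH) should give the racemic 2,3-trans-flavan-3-ol F4, and Dess–Martin oxidation should give 12.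

Step 5.
- What may go wrong: face discrimination may be insufficient for a ketone flanked by CH2 and CH(Ar)O. Racemisation may be slower than reduction, and the base may cause aldol self-condensation.
- Fallback: it sets out from 12 and comes back at 13. L-Selectride (THF, −78 °C), the standard cis-selective reduction of flavan-3-ones, should give the racemic cis alcohol F5. Preparative chromatography on a chiral phase separates 13 from its (2S,3S) enantiomer F6. F6 is returned to the stereolabile ketone 12 by Dess–Martin oxidation and recycled.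

Step 14.
- What may go wrong: attack at the doubly ortho-substituted C6 may be sluggish. The electrophile may condense with itself through its uncapped C6. Acid may scramble the new interflavan bond, and free hydroxyls may be O-alkylated.
- Fallback: it sets out from 15 and comes back at 24. BF3·OEt2 and 2,6-dimethylbenzenethiol (CH2Cl2, −78 °C) exchange the 4-alkoxy group for sulfur to give the 4β-arylthio ether F7. This ether is inert to hard acids. It is ionised instead by a thiophilic silver salt (AgBF4, 2,6-di-tert-butylpyridine, CH2Cl2, −40 °C) in the presence of 23, so that the cation is released slowly in a buffered, non-acidic medium.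

Further compounds
F1 | step 4 | (E)-3-[2,4-bis(benzyloxy)-6-hydroxyphenyl]-1-[4-(benzyloxy)phenyl]prop-2-en-1-one | O=C(/C=C/c1c(O)cc(OCc2ccccc2)cc1OCc1ccccc1)c1ccc(OCc2ccccc2)cc1
F2 | step 4 | rac-(E)-3-[2,4-bis(benzyloxy)-6-hydroxyphenyl]-1-[4-(benzyloxy)phenyl]prop-2-en-1-ol | OC(/C=C/c1c(O)cc(OCc2ccccc2)cc1OCc1ccccc1)c1ccc(OCc2ccccc2)cc1
F3 | step 4 | rac-5,7-bis(benzyloxy)-2-[4-(benzyloxy)phenyl]-2H-chromene | C1(c2ccc(OCc3ccccc3)cc2)C=Cc2c(OCc3ccccc3)cc(OCc3ccccc3)cc2O1
F4 | step 4 | rac-2,3-trans-5,7-bis(benzyloxy)-2-[4-(benzyloxy)phenyl]chroman-3-ol (both enantiomers) | O[C@H]1Cc2c(OCc3ccccc3)cc(OCc3ccccc3)cc2O[C@@H]1c1ccc(OCc2ccccc2)cc1.O[C@@H]1Cc2c(OCc3ccccc3)cc(OCc3ccccc3)cc2O[C@H]1c1ccc(OCc2ccccc2)cc1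
F5 | step 5 | rac-2,3-cis-5,7-bis(benzyloxy)-2-[4-(benzyloxy)phenyl]chroman-3-ol (both enantiomers) | O[C@@H]1Cc2c(OCc3ccccc3)cc(OCc3ccccc3)cc2O[C@@H]1c1ccc(OCc2ccccc2)cc1.O[C@H]1Cc2c(OCc3ccccc3)cc(OCc3ccccc3)cc2O[C@H]1c1ccc(OCc2ccccc2)cc1
F6 | step 5 | (2S,3S)-5,7-bis(benzyloxy)-2-[4-(benzyloxy)phenyl]chroman-3-ol | O[C@H]1Cc2c(OCc3ccccc3)cc(OCc3ccccc3)cc2O[C@H]1c1ccc(OCc2ccccc2)cc1
F7 | step 14 | 8-bromo-4β-(2,6-dimethylphenylthio)-5,7,4'-tri-O-benzylepiafzelechin | Cc1cccc(C)c1S[C@H]1c2c(OCc3ccccc3)cc(OCc3ccccc3)c(Br)c2O[C@H](c2ccc(OCc3ccccc3)cc2)[C@@H]1O
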